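**Retrosynthetic overview**

1. The plan rests on ring A, a pentasubstituted benzene whose C4a is surrounded by four oxygens (C5–OH, C6–OMe, C7–OH, C8a–O1) that must all be told apart. Ring A is therefore built de novo and not taken from a phloroglucinol.
2. Last moves: C4=O from a silyl-protected carbinol, benzyl ethers off by hydrogenolysis, and ring C (closed second) formed at O1–C2 by Mitsunobu etherification of the C8a phenol.
3. Key disconnection: ring A (closed first) by thermal benzannulation of 3-(benzyloxy)-4-methoxycyclobutenone with a chain-bearing triisopropylsiloxyalkyne, which makes C4a–C5, C8–C8a and C5–C6.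
4. Siloxyalkyne: C3 (and a throw-away C4 carbinol) from an Evans syn aldol of the ring B arylacetyl imide with 3-(trimethylsilyl)propynal, so C3 never sits next to an aldehyde; then reduction, silylation and acetylide oxidation.
5. Cyclobutenone: [2+2] cycloaddition of methoxyketene with benzyl ethynyl ether, which brings the C7 benzyl group in directly.

Key step: step 14

Remark on the chemistry: the configuration of the C4 carbinol is immaterial because it is oxidised in step 19, so the syn-aldol epimer is drawn throughout. Benzyl ethynyl ether 24 is kept as a cold ether solution and used at once.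

**Route**

Step 1
Reactants: 1 3-hydroxy-4,5-dimethoxybenzaldehyde
Product: 2 3-(benzyloxy)-4,5-dimethoxybenzaldehyde
Conditions: BnBr, K2CO3, DMF, rt
Reagents that add atoms: benzyl bromide, BrCc1ccccc1
Why: Williamson ether synthesis: the phenoxide formed with K2CO3 is alkylated by benzyl bromide in an SN2 reaction, and the non-enolisable aldehyde is inert to these conditions.

Step 2
Reactants: 2 3-(benzyloxy)-4,5-dimethoxybenzaldehyde
Product: 3 rac-1-[3-(benzyloxy)-4,5-dimethoxyphenyl]-2,2,2-trichloroethan-1-ol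
Conditions: CHCl3, DBU, 0 °C → rt
Reagents that add atoms: chloroform, ClC(Cl)Cl
Why: Amidine-promoted addition of the trichloromethyl anion from chloroform to the non-enolisable aldehyde, a known route to aryl trichloromethyl carbinols, should give the carbinol, whose racemic centre is erased in step 3.

Step 3
Reactants: 3 rac-1-[3-(benzyloxy)-4,5-dimethoxyphenyl]-2,2,2-trichloroethan-1-ol
Product: 6 [3-(benzyloxy)-4,5-dimethoxyphenyl]acetic acid, via gem-dichloroepoxide 4 (not isolated), via arylacetyl chloride 5 (not isolated)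
Conditions: NaBH4, NaOH, t-BuOH, 55 °C; then aq. HCl
Reagents that add atoms: sodium hydroxide, [Na+].[OH-]
Why: Jocic-type reductive homologation: the alkoxide closes to epoxide 4, borohydride opens it at the benzylic carbon to give acyl chloride 5, and hydroxide hydrolyses this to the arylacetate, so the chain grows by one carbon without touching the benzyl or methyl ethers.

Step 4
Reactants: 6 [3-(benzyloxy)-4,5-dimethoxyphenyl]acetic acid; 7 (4S)-4-benzyl-1,3-oxazolidin-2-one
Product: 9 (4S)-4-benzyl-3-{[3-(benzyloxy)-4,5-dimethoxyphenyl]acetyl}-1,3-oxazolidin-2-one, via mixed pivalic anhydride 8 (not isolated)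
Conditions: t-BuCOCl, Et3N, THF, –20 °C; then 7, LiCl, rt
Reagents that add atoms: none
Why: N-Acylation of the oxazolidinone through the mixed anhydride (LiCl/Et3N protocol), in which the nucleophile attacks the unhindered arylacetyl carbonyl and not the pivaloyl one.

Step 5
Reactants: 9 (4S)-4-benzyl-3-{[3-(benzyloxy)-4,5-dimethoxyphenyl]acetyl}-1,3-oxazolidin-2-one; 10 3-(trimethylsilyl)prop-2-ynal
Product: 12 (4S)-4-benzyl-3-{(2S,3S)-2-[3-(benzyloxy)-4,5-dimethoxyphenyl]-3-hydroxy-5-(trimethylsilyl)pent-4-ynoyl}-1,3-oxazolidin-2-one, via Z-boron enolate 11 (not isolated)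
Conditions: Bu2BOTf, i-Pr2NEt, CH2Cl2, –78 → 0 °C; 10, –78 → 0 °C; pH 7 buffer, MeOH, H2O2, 0 °C
Reagents that add atoms: none
Why: Evans syn aldol reaction: soft enolisation gives the Z-boron enolate, which adds to the ynal through a Zimmerman–Traxler chair on the face away from the benzyl group of the (S)-auxiliary, so the aryl-bearing carbon (future C3, R in the target) is set by the auxiliary and the carbinol (future C4) is set syn to it by the chair.

Step 6
Reactants: 12 (4S)-4-benzyl-3-{(2S,3S)-2-[3-(benzyloxy)-4,5-dimethoxyphenyl]-3-hydroxy-5-(trimethylsilyl)pent-4-ynoyl}-1,3-oxazolidin-2-one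
Product: 13 (4S)-4-benzyl-3-{(2S,3S)-2-[3-(benzyloxy)-4,5-dimethoxyphenyl]-3-[(tert-butyldimethylsilyl)oxy]-5-(trimethylsilyl)pent-4-ynoyl}-1,3-oxazolidin-2-one
Conditions: t-BuMe2SiOTf, 2,6-lutidine, CH2Cl2, –78 → 0 °C
Reagents that add atoms: tert-butyldimethylsilyl trifluoromethanesulfonate, CC(C)(C)[Si](C)(C)OS(=O)(=O)C(F)(F)F
Why: Silylation of the secondary alcohol with a silyl triflate and 2,6-lutidine blocks retro-aldol cleavage and marks the C4 oxygen with the silyl group that is to survive longest.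

Step 7
Reactants: 13 (4S)-4-benzyl-3-{(2S,3S)-2-[3-(benzyloxy)-4,5-dimethoxyphenyl]-3-[(tert-butyldimethylsilyl)oxy]-5-(trimethylsilyl)pent-4-ynoyl}-1,3-oxazolidin-2-one
Product: 14 (2R,3S)-2-[3-(benzyloxy)-4,5-dimethoxyphenyl]-3-[(tert-butyldimethylsilyl)oxy]-5-(trimethylsilyl)pent-4-yn-1-ol
Conditions: LiBH4, MeOH (1 equiv), THF, 0 °C
Reagents that add atoms: none
Why: Reductive cleavage of the N-acyl oxazolidinone with LiBH4 (hydride adds to the exocyclic imide carbonyl) frees the auxiliary and turns C2 into a primary alcohol, so C3 is no longer next to a carbonyl group and cannot epimerise.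

Step 8
Reactants: 14 (2R,3S)-2-[3-(benzyloxy)-4,5-dimethoxyphenyl]-3-[(tert-butyldimethylsilyl)oxy]-5-(trimethylsilyl)pent-4-yn-1-ol
Product: 15 {[(2R,3S)-2-[3-(benzyloxy)-4,5-dimethoxyphenyl]-3-[(tert-butyldimethylsilyl)oxy]-5-(trimethylsilyl)pent-4-yn-1-yl]oxy}triethylsilane
Conditions: Et3SiCl, imidazole, CH2Cl2, 0 °C
Reagents that add atoms: chlorotriethylsilane, CC[Si](Cl)(CC)CC
Why: Silylation of the primary alcohol with Et3SiCl and imidazole puts a more fluoride-labile silyl ether on the C2 oxygen than the one on the hindered C4 oxygen.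

Step 9
Reactants: 15 {[(2R,3S)-2-[3-(benzyloxy)-4,5-dimethoxyphenyl]-3-[(tert-butyldimethylsilyl)oxy]-5-(trimethylsilyl)pent-4-yn-1-yl]oxy}triethylsilane
Product: 16 {[(2R,3S)-2-[3-(benzyloxy)-4,5-dimethoxyphenyl]-3-[(tert-butyldimethylsilyl)oxy]pent-4-yn-1-yl]oxy}triethylsilane
Conditions: K2CO3 (0.2 equiv), MeOH, 0 °C
Reagents that add atoms: none
Why: Protodesilylation of the alkynylsilane by methoxide: the C(sp)–Si bond is cleaved far faster than the O–Si bonds of the triethylsilyl and tert-butyldimethylsilyl ethers at 0 °C.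

Step 10
Reactants: 16 {[(2R,3S)-2-[3-(benzyloxy)-4,5-dimethoxyphenyl]-3-[(tert-butyldimethylsilyl)oxy]pent-4-yn-1-yl]oxy}triethylsilane
Product: 19 {[(3S,4R)-4-[3-(benzyloxy)-4,5-dimethoxyphenyl]-3-[(tert-butyldimethylsilyl)oxy]-5-[(triethylsilyl)oxy]pent-1-yn-1-yl]oxy}tri(propan-2-yl)silane, via lithium acetylide 17 (not isolated), via lithium ynolate 18 (not isolated)
Conditions: LiN(SiMe3)2, THF, –78 °C; t-BuOOLi (from t-BuOOH + LiN(SiMe3)2), –78 → 0 °C; i-Pr3SiOTf, –78 → 0 °C
Reagents that add atoms: tert-butyl hydroperoxide, CC(C)(C)OO; triisopropylsilyl trifluoromethanesulfonate, CC(C)[Si](OS(=O)(=O)C(F)(F)F)(C(C)C)C(C)C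
Why: Julia-type oxidation of the lithium acetylide with lithium tert-butyl peroxide gives the lithium ynolate, which the bulky silyl triflate traps on oxygen, the standard entry to triisopropylsilyl ynol ethers from terminal alkynes.

Step 11
Reactants: 20 benzyl alcohol; 21 trichloroethylene
Product: 22 benzyl (E)-1,2-dichlorovinyl ether
Conditions: KH, THF, 0 °C; then 21, –50 °C → rt
Reagents that add atoms: none
Why: Benzyl alkoxide adds to dichloroacetylene generated in the flask from trichloroethylene (elimination–addition with trans addition), the known entry to (E)-1,2-dichlorovinyl ethers.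

Step 12
Reactants: 22 benzyl (E)-1,2-dichlorovinyl ether
Product: 24 benzyl ethynyl ether, via lithium benzyloxyacetylide 23 (not isolated)
Conditions: n-BuLi (2.2 equiv), Et2O, –78 → –40 °C; then H2O, –78 °C
Reagents that add atoms: none
Why: Two equivalents of n-BuLi effect dehydrochlorination to the chloroalkynyl ether and then chlorine–lithium exchange to the lithium alkoxyacetylide, and protonation at low temperature gives the terminal ynol ether before it can rearrange.

Step 13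
Reactants: 25 methoxyacetyl chloride; 24 benzyl ethynyl ether
Product: 27 rac-3-(benzyloxy)-4-methoxycyclobut-2-en-1-one, via methoxyketene 26 (not isolated)
Conditions: Et3N (slow addition), Et2O, 0 °C → rt
Reagents that add atoms: none
Why: Ketene–alkoxyacetylene [2+2] cycloaddition: methoxyketene, made by dehydrochlorination of the acid chloride, is attacked at its carbonyl carbon by the nucleophilic terminal carbon of the ynol ether, which places the benzyloxy group at C3 and the methoxy group at C4 of the cyclobutenone (racemic at C4, which is of no consequence).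

Step 14
Reactants: 19 {[(3S,4R)-4-[3-(benzyloxy)-4,5-dimethoxyphenyl]-3-[(tert-butyldimethylsilyl)oxy]-5-[(triethylsilyl)oxy]pent-1-yn-1-yl]oxy}tri(propan-2-yl)silane; 27 rac-3-(benzyloxy)-4-methoxycyclobut-2-en-1-one
Product: 32 3-(benzyloxy)-6-{(1S,2R)-2-[3-(benzyloxy)-4,5-dimethoxyphenyl]-1-[(tert-butyldimethylsilyl)oxy]-3-[(triethylsilyl)oxy]propyl}-2-methoxy-5-[(triisopropylsilyl)oxy]phenol, via vinylketene 28 (not isolated), via 4-vinylcyclobutenone 29 (not isolated), via dienylketene 30 (not isolated), via cyclohexa-2,4-dienone 31 (not isolated)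
Conditions: 27 (2 equiv), PhMe, 80 → 110 °C, Ar
Reagents that add atoms: none
Why: Heating opens cyclobutenone 27 in a four-electron electrocyclic reaction (methoxy group turning outward) to vinylketene 28, whose ketene C=C adds the siloxyalkyne in a [2+2] cycloaddition to give 29; this opens again to dienylketene 30, which closes to dienone 31 and tautomerises to phenol 32. The closest known reaction is the Danheiser benzannulation of cyclobutenones with siloxyalkynes. Ring A is closed by the disrotatory 6π electrocyclisation that joins the former ketene carbon (C5) to the methoxy-bearing carbon (C6), after the [2+2] step has made C4a–C5 and C8–C8a. No lasting stereocentre is formed, and the non-enolisable C3 and C4 centres of the chain are untouched by the neutral thermal conditions. The step needs the regiochemistry of the ketene–ynol ether cycloaddition, which the polarisation of the siloxyalkyne secures: its nucleophilic chain-bearing carbon bonds to the electrophilic ketene carbonyl carbon, so the chain ends between the new hydroxyl (C5) and the siloxy group (C8a), with methoxy on C6 and benzyloxy on C7.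

Step 15
Reactants: 32 3-(benzyloxy)-6-{(1S,2R)-2-[3-(benzyloxy)-4,5-dimethoxyphenyl]-1-[(tert-butyldimethylsilyl)oxy]-3-[(triethylsilyl)oxy]propyl}-2-methoxy-5-[(triisopropylsilyl)oxy]phenol
Product: 33 {[(1S,2R)-1-[2,4-bis(benzyloxy)-3-methoxy-6-(triisopropylsilyloxy)phenyl]-2-[3-(benzyloxy)-4,5-dimethoxyphenyl]-3-(triethylsilyloxy)propyl]oxy}(tert-butyl)dimethylsilane
Conditions: NaH, BnBr, DMF, 0 °C → rt
Reagents that add atoms: benzyl bromide, BrCc1ccccc1
Why: Williamson benzylation of the only free hydroxyl group, the C5 phenol, so that it cannot compete with the C8a oxygen in the ring closure; the phenoxide is formed with NaH so that no oxygen base attacks the aryl silyl ether.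

Step 16
Reactants: 33 {[(1S,2R)-1-[2,4-bis(benzyloxy)-3-methoxy-6-(triisopropylsilyloxy)phenyl]-2-[3-(benzyloxy)-4,5-dimethoxyphenyl]-3-(triethylsilyloxy)propyl]oxy}(tert-butyl)dimethylsilane
Product: 34 3,5-bis(benzyloxy)-2-{(1S,2R)-2-[3-(benzyloxy)-4,5-dimethoxyphenyl]-1-[(tert-butyldimethylsilyl)oxy]-3-hydroxypropyl}-4-methoxyphenol
Conditions: Bu4NF (2.2 equiv), AcOH (2.2 equiv), THF, 0 °C
Reagents that add atoms: none
Why: Fluoride-mediated desilylation graded by Si–O lability: the aryl triisopropylsilyl ether and the primary triethylsilyl ether are cleaved at 0 °C, while the secondary tert-butyldimethylsilyl ether, flanked by the 2,6-disubstituted arene and the C3 branch, should persist.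

Step 17
Reactants: 34 3,5-bis(benzyloxy)-2-{(1S,2R)-2-[3-(benzyloxy)-4,5-dimethoxyphenyl]-1-[(tert-butyldimethylsilyl)oxy]-3-hydroxypropyl}-4-methoxyphenol
Product: 35 tert-butyl{[(3R,4S)-5,7-bis(benzyloxy)-3-[3-(benzyloxy)-4,5-dimethoxyphenyl]-6-methoxy-3,4-dihydro-2H-chromen-4-yl]oxy}dimethylsilane
Conditions: PPh3, DIAD, THF, 0 °C → rt
Reagents that add atoms: none
Why: Mitsunobu etherification: the phenol is the acidic partner and the activated primary alcohol is displaced in an intramolecular SN2 reaction (6-exo-tet) that closes ring C at O1–C2 without touching C3.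

Step 18
Reactants: 35 tert-butyl{[(3R,4S)-5,7-bis(benzyloxy)-3-[3-(benzyloxy)-4,5-dimethoxyphenyl]-6-methoxy-3,4-dihydro-2H-chromen-4-yl]oxy}dimethylsilane
Product: 36 (3R,4S)-5,7-bis(benzyloxy)-3-[3-(benzyloxy)-4,5-dimethoxyphenyl]-6-methoxy-3,4-dihydro-2H-chromen-4-ol
Conditions: Bu4NF, THF, rt → 45 °C
Reagents that add atoms: none
Why: Fluoride cleavage of the remaining hindered silyl ether under more forcing conditions; the basic medium avoids acid-promoted ionisation of the electron-rich benzylic alcohol.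

Step 19
Reactants: 36 (3R,4S)-5,7-bis(benzyloxy)-3-[3-(benzyloxy)-4,5-dimethoxyphenyl]-6-methoxy-3,4-dihydro-2H-chromen-4-ol
Product: 37 (3R)-5,7-bis(benzyloxy)-3-[3-(benzyloxy)-4,5-dimethoxyphenyl]-6-methoxy-2,3-dihydro-4H-chromen-4-one
Conditions: Dess–Martin periodinane, NaHCO3, CH2Cl2, 0 °C → rt
Reagents that add atoms: none
Why: Dess–Martin oxidation of the benzylic secondary alcohol to the ketone under amine-free, near-neutral conditions, chosen because C3 becomes enolisable at this point.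

Step 20
Reactants: 37 (3R)-5,7-bis(benzyloxy)-3-[3-(benzyloxy)-4,5-dimethoxyphenyl]-6-methoxy-2,3-dihydro-4H-chromen-4-one
Product: 38 (3R)-5,7-dihydroxy-3-(3-hydroxy-4,5-dimethoxyphenyl)-6-methoxy-2,3-dihydro-4H-chromen-4-one
Conditions: H2 (1 atm), 10% Pd/C, EtOAc, rt
Reagents that add atoms: none
Why: Hydrogenolysis of the three benzyl ethers over palladium on carbon in a neutral solvent, which should leave the aryl ketone and the base-sensitive C3 centre alone.

**Compound list**

1 | 3-hydroxy-4,5-dimethoxybenzaldehyde | COc1cc(C=O)cc(O)c1OC | starting material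
2 | 3-(benzyloxy)-4,5-dimethoxybenzaldehyde | COc1cc(C=O)cc(OCc2ccccc2)c1OC | intermediate
3 | rac-1-[3-(benzyloxy)-4,5-dimethoxyphenyl]-2,2,2-trichloroethan-1-ol | COc1cc(C(O)C(Cl)(Cl)Cl)cc(OCc2ccccc2)c1OC | intermediate
4 | 3-[3-(benzyloxy)-4,5-dimethoxyphenyl]-2,2-dichlorooxirane | COc1cc(C2OC2(Cl)Cl)cc(OCc2ccccc2)c1OC | intermediate
5 | [3-(benzyloxy)-4,5-dimethoxyphenyl]acetyl chloride | COc1cc(CC(Cl)=O)cc(OCc2ccccc2)c1OC | intermediate
6 | [3-(benzyloxy)-4,5-dimethoxyphenyl]acetic acid | COc1cc(CC(=O)O)cc(OCc2ccccc2)c1OC | intermediate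
7 | (4S)-4-benzyl-1,3-oxazolidin-2-one | O=C1N[C@@H](Cc2ccccc2)CO1 | starting material
8 | [3-(benzyloxy)-4,5-dimethoxyphenyl]acetic pivalic anhydride | COc1cc(CC(=O)OC(=O)C(C)(C)C)cc(OCc2ccccc2)c1OC | intermediate
9 | (4S)-4-benzyl-3-{[3-(benzyloxy)-4,5-dimethoxyphenyl]acetyl}-1,3-oxazolidin-2-one | O=C1OC[C@H](Cc2ccccc2)N1C(=O)Cc1cc(OC)c(OC)c(OCc2ccccc2)c1 | intermediate
10 | 3-(trimethylsilyl)prop-2-ynal | C[Si](C)(C)C#CC=O | starting material
11 | (Z)-dibutylboron enolate of 9 (O-boryl and aryl cis) | CCCCB(CCCC)O/C(=C\c1cc(OC)c(OC)c(OCc2ccccc2)c1)N1[C@@H](Cc2ccccc2)COC1=O | intermediate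
12 | (4S)-4-benzyl-3-{(2S,3S)-2-[3-(benzyloxy)-4,5-dimethoxyphenyl]-3-hydroxy-5-(trimethylsilyl)pent-4-ynoyl}-1,3-oxazolidin-2-one | O=C1OC[C@H](Cc2ccccc2)N1C(=O)[C@@H](c1cc(OC)c(OC)c(OCc2ccccc2)c1)[C@H](O)C#C[Si](C)(C)C | intermediate
13 | (4S)-4-benzyl-3-{(2S,3S)-2-[3-(benzyloxy)-4,5-dimethoxyphenyl]-3-[(tert-butyldimethylsilyl)oxy]-5-(trimethylsilyl)pent-4-ynoyl}-1,3-oxazolidin-2-one | O=C1OC[C@H](Cc2ccccc2)N1C(=O)[C@@H](c1cc(OC)c(OC)c(OCc2ccccc2)c1)[C@H](O[Si](C)(C)C(C)(C)C)C#C[Si](C)(C)C | intermediate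
14 | (2R,3S)-2-[3-(benzyloxy)-4,5-dimethoxyphenyl]-3-[(tert-butyldimethylsilyl)oxy]-5-(trimethylsilyl)pent-4-yn-1-ol | OC[C@@H](c1cc(OC)c(OC)c(OCc2ccccc2)c1)[C@H](O[Si](C)(C)C(C)(C)C)C#C[Si](C)(C)C | intermediate
15 | {[(2R,3S)-2-[3-(benzyloxy)-4,5-dimethoxyphenyl]-3-[(tert-butyldimethylsilyl)oxy]-5-(trimethylsilyl)pent-4-yn-1-yl]oxy}triethylsilane | CC[Si](CC)(CC)OC[C@@H](c1cc(OC)c(OC)c(OCc2ccccc2)c1)[C@H](O[Si](C)(C)C(C)(C)C)C#C[Si](C)(C)C | intermediate
16 | {[(2R,3S)-2-[3-(benzyloxy)-4,5-dimethoxyphenyl]-3-[(tert-butyldimethylsilyl)oxy]pent-4-yn-1-yl]oxy}triethylsilane | CC[Si](CC)(CC)OC[C@@H](c1cc(OC)c(OC)c(OCc2ccccc2)c1)[C@H](O[Si](C)(C)C(C)(C)C)C#C | intermediate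
17 | lithium acetylide of 16 | CC[Si](CC)(CC)OC[C@@H](c1cc(OC)c(OC)c(OCc2ccccc2)c1)[C@H](O[Si](C)(C)C(C)(C)C)C#C[Li] | intermediate
18 | lithium (3S,4R)-4-[3-(benzyloxy)-4,5-dimethoxyphenyl]-3-[(tert-butyldimethylsilyl)oxy]-5-[(triethylsilyl)oxy]pent-1-yn-1-olate | CC[Si](CC)(CC)OC[C@@H](c1cc(OC)c(OC)c(OCc2ccccc2)c1)[C@H](O[Si](C)(C)C(C)(C)C)C#CO[Li] | intermediate
19 | {[(3S,4R)-4-[3-(benzyloxy)-4,5-dimethoxyphenyl]-3-[(tert-butyldimethylsilyl)oxy]-5-[(triethylsilyl)oxy]pent-1-yn-1-yl]oxy}tri(propan-2-yl)silane | CC[Si](CC)(CC)OC[C@@H](c1cc(OC)c(OC)c(OCc2ccccc2)c1)[C@H](O[Si](C)(C)C(C)(C)C)C#CO[Si](C(C)C)(C(C)C)C(C)C | intermediate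
20 | benzyl alcohol | OCc1ccccc1 | starting material
21 | trichloroethylene | ClC=C(Cl)Cl | starting material
22 | benzyl (E)-1,2-dichlorovinyl ether | Cl/C=C(/Cl)OCc1ccccc1 | intermediate
23 | lithium benzyloxyacetylide | [Li]C#COCc1ccccc1 | intermediate
24 | benzyl ethynyl ether | C#COCc1ccccc1 | intermediate
25 | methoxyacetyl chloride | COCC(Cl)=O | starting material
26 | methoxyketene | COC=C=O | intermediate
27 | rac-3-(benzyloxy)-4-methoxycyclobut-2-en-1-one | COC1C(=O)C=C1OCc1ccccc1 | intermediate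
28 | (3Z)-3-(benzyloxy)-4-methoxybuta-1,3-dien-1-one | O=C=C/C(OCc1ccccc1)=C/OC | intermediate
29 | 4-[(Z)-1-(benzyloxy)-2-methoxyethenyl]-2-{(1S,2R)-2-[3-(benzyloxy)-4,5-dimethoxyphenyl]-1-[(tert-butyldimethylsilyl)oxy]-3-[(triethylsilyl)oxy]propyl}-3-[(triisopropylsilyl)oxy]cyclobut-2-en-1-one (mixture at ring C4) | CC[Si](CC)(CC)OC[C@@H](c1cc(OC)c(OC)c(OCc2ccccc2)c1)[C@H](O[Si](C)(C)C(C)(C)C)C1=C(O[Si](C(C)C)(C(C)C)C(C)C)C(/C(OCc2ccccc2)=C/OC)C1=O | intermediate
30 | (3E,5Z)-5-(benzyloxy)-6-methoxy-3-[(triisopropylsilyl)oxy]hexa-1,3,5-trien-1-one carrying the same (1S,2R) chain at C2 | CC[Si](CC)(CC)OC[C@@H](c1cc(OC)c(OC)c(OCc2ccccc2)c1)[C@H](O[Si](C)(C)C(C)(C)C)C(=C=O)/C(O[Si](C(C)C)(C(C)C)C(C)C)=C\C(OCc2ccccc2)=C\OC | intermediate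
31 | 5-(benzyloxy)-6-methoxy-3-[(triisopropylsilyl)oxy]cyclohexa-2,4-dien-1-one carrying the same (1S,2R) chain at C2 (mixture at C6) | CC[Si](CC)(CC)OC[C@@H](c1cc(OC)c(OC)c(OCc2ccccc2)c1)[C@H](O[Si](C)(C)C(C)(C)C)C1=C(O[Si](C(C)C)(C(C)C)C(C)C)C=C(OCc2ccccc2)C(OC)C1=O | intermediate
32 | 3-(benzyloxy)-6-{(1S,2R)-2-[3-(benzyloxy)-4,5-dimethoxyphenyl]-1-[(tert-butyldimethylsilyl)oxy]-3-[(triethylsilyl)oxy]propyl}-2-methoxy-5-[(triisopropylsilyl)oxy]phenol | CC[Si](CC)(CC)OC[C@@H](c1cc(OC)c(OC)c(OCc2ccccc2)c1)[C@H](O[Si](C)(C)C(C)(C)C)c1c(O)c(OC)c(OCc2ccccc2)cc1O[Si](C(C)C)(C(C)C)C(C)C | intermediate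
33 | {[(1S,2R)-1-[2,4-bis(benzyloxy)-3-methoxy-6-(triisopropylsilyloxy)phenyl]-2-[3-(benzyloxy)-4,5-dimethoxyphenyl]-3-(triethylsilyloxy)propyl]oxy}(tert-butyl)dimethylsilane | CC[Si](CC)(CC)OC[C@@H](c1cc(OC)c(OC)c(OCc2ccccc2)c1)[C@H](O[Si](C)(C)C(C)(C)C)c1c(OCc2ccccc2)c(OC)c(OCc2ccccc2)cc1O[Si](C(C)C)(C(C)C)C(C)C | intermediate
34 | 3,5-bis(benzyloxy)-2-{(1S,2R)-2-[3-(benzyloxy)-4,5-dimethoxyphenyl]-1-[(tert-butyldimethylsilyl)oxy]-3-hydroxypropyl}-4-methoxyphenol | OC[C@@H](c1cc(OC)c(OC)c(OCc2ccccc2)c1)[C@H](O[Si](C)(C)C(C)(C)C)c1c(OCc2ccccc2)c(OC)c(OCc2ccccc2)cc1O | intermediate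
35 | tert-butyl{[(3R,4S)-5,7-bis(benzyloxy)-3-[3-(benzyloxy)-4,5-dimethoxyphenyl]-6-methoxy-3,4-dihydro-2H-chromen-4-yl]oxy}dimethylsilane | COc1cc([C@@H]2COc3cc(OCc4ccccc4)c(OC)c(OCc4ccccc4)c3[C@H]2O[Si](C)(C)C(C)(C)C)cc(OCc2ccccc2)c1OC | intermediate
36 | (3R,4S)-5,7-bis(benzyloxy)-3-[3-(benzyloxy)-4,5-dimethoxyphenyl]-6-methoxy-3,4-dihydro-2H-chromen-4-ol | COc1cc([C@@H]2COc3cc(OCc4ccccc4)c(OC)c(OCc4ccccc4)c3[C@H]2O)cc(OCc2ccccc2)c1OC | intermediate
37 | (3R)-5,7-bis(benzyloxy)-3-[3-(benzyloxy)-4,5-dimethoxyphenyl]-6-methoxy-2,3-dihydro-4H-chromen-4-one | COc1cc([C@@H]2COc3cc(OCc4ccccc4)c(OC)c(OCc4ccccc4)c3C2=O)cc(OCc2ccccc2)c1OC | intermediate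
38 | (3R)-5,7-dihydroxy-3-(3-hydroxy-4,5-dimethoxyphenyl)-6-methoxy-2,3-dihydro-4H-chromen-4-one (CNP0258659.1) | COc1cc([C@@H]2COc3cc(O)c(OC)c(O)c3C2=O)cc(O)c1OC | target

**Step count**

Total: 20 steps. Longest linear sequence: 17 steps (steps 1–10, then 14–20); the cyclobutenone branch (steps 11–13) joins at step 14.

**Steps most likely to fail**

1. Step 14 (key step). What may go wrong: capture of the vinylketene by the α-branched siloxyalkyne may be slower than ketene dimerisation or acylation of the new phenol, and on prolonged heating the ortho-hydroxybenzyl silyl ether may eliminate silanol.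
Fallback: ring A is taken from a symmetrical phenol whose single hydroxyl is already the future O1. It sets out from acid 6 and comes back to the route at ketone 37.
   - Commercial methyl 3,5-dihydroxy-4-methoxybenzoate would be benzylated (BnBr, K2CO3) to methyl 3,5-bis(benzyloxy)-4-methoxybenzoate F1.
   - MeMgBr would give 2-[3,5-bis(benzyloxy)-4-methoxyphenyl]propan-2-ol F2, and a Hock-type hydroperoxide rearrangement (H2O2, BF3·OEt2) would give 3,5-bis(benzyloxy)-4-methoxyphenol F3.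
   - Friedel–Crafts acylation of F3 with acid 6, activated as its mixed trifluoroacetic anhydride, would give 1-[4,6-bis(benzyloxy)-2-hydroxy-5-methoxyphenyl]-2-[3-(benzyloxy)-4,5-dimethoxyphenyl]ethan-1-one F4. The two ortho positions are equivalent, so no 6- versus 8-methoxy ambiguity arises.
   - Me2NCH(OMe)2 would close the isoflavone 5,7-bis(benzyloxy)-3-[3-(benzyloxy)-4,5-dimethoxyphenyl]-6-methoxy-4H-chromen-4-one F5.
   - Asymmetric transfer hydrogenation with dynamic kinetic resolution (RuCl(p-cymene)(TsDPEN) in the enantiomeric form that delivers the 3R centre, HCO2H/Et3N) would give the cis alcohol (3R,4R)-5,7-bis(benzyloxy)-3-[3-(benzyloxy)-4,5-dimethoxyphenyl]-6-methoxy-3,4-dihydro-2H-chromen-4-ol F6.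
   - Dess–Martin oxidation of F6 would give 37.

2. Step 13. What may go wrong: methoxyketene may dimerise, or benzyl ethynyl ether may rearrange or polymerise, before the cycloaddition takes place; the strained vinylogous ester may also open on isolation.
Fallback: the cyclobutenone is bypassed and the same vinylketene is made by 1,4-dehydrochlorination. It sets out from siloxyalkyne 19 and benzyl alcohol 20 and comes back at phenol 32.
   - Commercial 3-methoxyprop-1-yne would be carboxylated (n-BuLi, ClCO2Me) to methyl 4-methoxybut-2-ynoate F7.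
   - Alkoxide-catalysed conjugate addition of 20 (cat. NaH, THF) would give methyl 3-(benzyloxy)-4-methoxybut-2-enoate F8.
   - LiOH would give 3-(benzyloxy)-4-methoxybut-2-enoic acid F9, and oxalyl chloride would give 3-(benzyloxy)-4-methoxybut-2-enoyl chloride F10.
   - Slow addition of Et3N to F10 and 19 in toluene (0 → 80 °C) would form vinylketene 28 (or its geometric isomer) in the flask; the [2+2] and electrocyclic sequence of step 14 then leads to 32.

3. Step 16. What may go wrong: fluoride may not discriminate cleanly between the primary triethylsilyl ether and the secondary benzylic silyl ether, or a silyl group may migrate to the freed phenol.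
Fallback: selectivity is moved from the desilylation to the ring closure. It sets out from 33 and comes back at alcohol 36.
   - Excess Bu4NF would remove all three silyl groups to give (1S,2R)-1-[2,4-bis(benzyloxy)-6-hydroxy-3-methoxyphenyl]-2-[3-(benzyloxy)-4,5-dimethoxyphenyl]propane-1,3-diol F11.
   - Mitsunobu closure (PPh3, DIAD) of F11 can form a six-membered ring only through the primary alcohol and the C8a phenol, and would give 36 directly.

**Further compounds**

F1 | step 14 | methyl 3,5-bis(benzyloxy)-4-methoxybenzoate | COC(=O)c1cc(OCc2ccccc2)c(OC)c(OCc2ccccc2)c1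
F2 | step 14 | 2-[3,5-bis(benzyloxy)-4-methoxyphenyl]propan-2-ol | CC(C)(O)c1cc(OCc2ccccc2)c(OC)c(OCc2ccccc2)c1
F3 | step 14 | 3,5-bis(benzyloxy)-4-methoxyphenol | COc1c(OCc2ccccc2)cc(O)cc1OCc1ccccc1
F4 | step 14 | 1-[4,6-bis(benzyloxy)-2-hydroxy-5-methoxyphenyl]-2-[3-(benzyloxy)-4,5-dimethoxyphenyl]ethan-1-one | COc1cc(CC(=O)c2c(O)cc(OCc3ccccc3)c(OC)c2OCc2ccccc2)cc(OCc2ccccc2)c1OC
F5 | step 14 | 5,7-bis(benzyloxy)-3-[3-(benzyloxy)-4,5-dimethoxyphenyl]-6-methoxy-4H-chromen-4-one | COc1cc(-c2coc3cc(OCc4ccccc4)c(OC)c(OCc4ccccc4)c3c2=O)cc(OCc2ccccc2)c1OC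
F6 | step 14 | (3R,4R)-5,7-bis(benzyloxy)-3-[3-(benzyloxy)-4,5-dimethoxyphenyl]-6-methoxy-3,4-dihydro-2H-chromen-4-ol | COc1cc([C@@H]2COc3cc(OCc4ccccc4)c(OC)c(OCc4ccccc4)c3[C@@H]2O)cc(OCc2ccccc2)c1OC
F7 | step 13 | methyl 4-methoxybut-2-ynoate | COCC#CC(=O)OC
F8 | step 13 | methyl 3-(benzyloxy)-4-methoxybut-2-enoate | COCC(OCc1ccccc1)=CC(=O)OC
F9 | step 13 | 3-(benzyloxy)-4-methoxybut-2-enoic acid | COCC(OCc1ccccc1)=CC(=O)O
F10 | step 13 | 3-(benzyloxy)-4-methoxybut-2-enoyl chloride | COCC(OCc1ccccc1)=CC(Cl)=O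
F11 | step 16 | (1S,2R)-1-[2,4-bis(benzyloxy)-6-hydroxy-3-methoxyphenyl]-2-[3-(benzyloxy)-4,5-dimethoxyphenyl]propane-1,3-diol | OC[C@@H](c1cc(OC)c(OC)c(OCc2ccccc2)c1)[C@H](O)c1c(OCc2ccccc2)c(OC)c(OCc2ccccc2)cc1O
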